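**Retrosynthetic overview**

- The target is a linear trimer, ring A–CH2–ring B–CH2–ring C, with no stereocentre. The strategy rests on ring A: it is a butanoylphloroglucinol ring whose C3, the carbon between the oxygen-bearing C2 and C4, carries two methyl groups. Rings A and B are therefore the same monomer apart from the two C3–CH3 bonds.
- Last disconnection: the ring B–CH2–ring C bridge. It is made by aminomethylation of the only free carbon of ring B, followed by elimination–addition with the 4-O-methyl ether of the monomer (ring C).
- Key disconnection: both C3–CH3 bonds of ring A. They are made by double C-methylation (CH3I, NaOCH3) of one ring of the symmetric methylenebis(butanoylphloroglucinol), which dearomatises that ring.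
- The symmetric dimer comes from 1-(2,4,6-trihydroxyphenyl)butan-1-one and formaldehyde. No ring is formed anywhere in the route; all three six-membered rings are carried in from this one monomer.

Key step: step 2

Remark on the chemistry: ring A is numbered C1 (butanoyl), C2 (enol OH), C3 (CMe2), C4 (enol OH), C5 (CH2 bridge), C6 (C=O). Its enol tautomers interconvert, so the tautomer written in each SMILES stands for the equilibrating compound. The ring C monomer is made in one step from the same butyrophenone and is not assumed to be purchasable.

**Step 1**
Reactants: 1 1-(2,4,6-trihydroxyphenyl)butan-1-one (2.5 equiv); 2 formaldehyde (1.0 equiv)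
Product: 4 1,1'-[methylenebis(2,4,6-trihydroxybenzene-3,1-diyl)]di(butan-1-one), via hydroxymethyl monomer 3 (not isolated)
Conditions: 37% aq. CH2O added slowly, 0.5 M aq. NaOH, N2, 0 °C to rt; then 1 M HCl; excess 1 recovered
Reagents that add atoms: none
Why: Lederer–Manasse hydroxymethylation of the phenolate of 1 gives 3, which loses water as a second phenolate of 1 adds (phenol–formaldehyde condensation); the two free ring carbons of 1 are equivalent, so only one constitution can form, and the excess of 1 should hold chain growth at the dimer.

**Step 2**
Reactants: 4 1,1'-[methylenebis(2,4,6-trihydroxybenzene-3,1-diyl)]di(butan-1-one); 5 iodomethane (2.0 equiv)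
Product: 7 2-butanoyl-6-[(3-butanoyl-2,4,6-trihydroxyphenyl)methyl]-3,5-dihydroxy-4,4-dimethylcyclohexa-2,5-dien-1-one, via mono-C-methyl dimer 6 (not isolated)
Conditions: NaOCH3 (4 equiv), CH3OH, N2, 0 °C; CH3I added slowly, 0 °C to rt, partial conversion; aq. HCl; 4 and 6 recovered and resubmitted
Reagents that add atoms: none
Why: NaOCH3 turns each ring of 4 into a polyphenolate, and SN2 attack of the unsubstituted ring carbon (C3, flanked by two oxygen-bearing carbons) on CH3I gives the 3-methyl arene 6. Renewed deprotonation and a second SN2 attack from the same, now more electron-rich carbon create the quaternary C3, after which the ring cannot rearomatise and rests as the enolised 2-acylcyclohexane-1,3,5-trione of ring A. The closest known reaction is the alkaline CH3I gem-dimethylation of monomeric acylphloroglucinols to acylfilicinic acids, applied here to a methylene-bridged dimer. No ring is closed and no stereocentre is formed, because C3 carries two identical methyl groups. The step needs C- over O-alkylation, which the hydrogen-bonding solvent CH3OH and the soft iodide electrophile favour, and it needs attack at C3 rather than at the bridge-bearing C5, which rests only on the greater hindrance of the carbon that carries the arylmethyl group. The two rings of 4 are identical, so it does not matter which one reacts, but stopping at one ring is statistical; CH3I is therefore limited to two equivalents, and the much more acidic 7 should be separable from 4 and 6 by extraction into a pH 6–7 aqueous buffer.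

**Step 3**
Reactants: 1 1-(2,4,6-trihydroxyphenyl)butan-1-one
Product: 8 1-(2,6-dihydroxy-4-methoxyphenyl)butan-1-one
Conditions: (CH3O)2SO2 (1.0 equiv), K2CO3 (1.0 equiv), acetone, rt
Reagents that add atoms: dimethyl sulfate, COS(=O)(=O)OC
Why: Williamson O-methylation; the 4-OH para to the ketone is the most acidic hydroxyl and the only one not held in a hydrogen bond to the carbonyl, so one equivalent of a hard sulfate electrophile with carbonate in acetone should etherify it selectively and at oxygen.

**Step 4**
Reactants: 7 2-butanoyl-6-[(3-butanoyl-2,4,6-trihydroxyphenyl)methyl]-3,5-dihydroxy-4,4-dimethylcyclohexa-2,5-dien-1-one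
Product: 9 2-butanoyl-6-[[3-butanoyl-5-[(dimethylamino)methyl]-2,4,6-trihydroxyphenyl]methyl]-3,5-dihydroxy-4,4-dimethylcyclohexa-2,5-dien-1-one
Conditions: CH2(N(CH3)2)2 (1.1 equiv), CH2Cl2, 0 °C to rt; crude product used directly
Reagents that add atoms: bis(dimethylamino)methane, CN(C)CN(C)C
Why: Mannich aminomethylation with a preformed aminal, activated by the acidic ring A enol of the substrate; the free carbon of ring B is the only unsubstituted ring carbon in 7, so only one C-aminomethyl product can form and no free formaldehyde is present to couple two molecules of 7.

**Step 5**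
Reactants: 9 2-butanoyl-6-[[3-butanoyl-5-[(dimethylamino)methyl]-2,4,6-trihydroxyphenyl]methyl]-3,5-dihydroxy-4,4-dimethylcyclohexa-2,5-dien-1-one; 8 1-(2,6-dihydroxy-4-methoxyphenyl)butan-1-one (3 equiv)
Product: 11 2-butanoyl-6-[[3-butanoyl-5-[(3-butanoyl-2,4-dihydroxy-6-methoxyphenyl)methyl]-2,4,6-trihydroxyphenyl]methyl]-3,5-dihydroxy-4,4-dimethylcyclohexa-2,5-dien-1-one (target CNP0178590.0), via ring B ortho-quinone methide 10 (not isolated)
Conditions: 1,4-dioxane, 80 °C, N2 stream to carry off HN(CH3)2; excess 8 recovered
Reagents that add atoms: none
Why: thermal elimination of dimethylamine from the zwitterionic phenolic Mannich base gives ortho-quinone methide 10, which is captured by conjugate (Friedel–Crafts-type) addition of the electron-rich C3 of 8; C3 and C5 of 8 are equivalent, so one regioisomer results, ring B of 10 has no free carbon and cannot self-condense, and the excess of 8 should suppress double alkylation of one ring C.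

**Compound list**

1 | 1-(2,4,6-trihydroxyphenyl)butan-1-one | CCCC(=O)c1c(O)cc(O)cc1O | starting material
2 | formaldehyde (37% aqueous) | C=O | starting material
3 | 1-[2,4,6-trihydroxy-3-(hydroxymethyl)phenyl]butan-1-one (formed in the flask) | CCCC(=O)c1c(O)cc(O)c(CO)c1O | intermediate
4 | 1,1'-[methylenebis(2,4,6-trihydroxybenzene-3,1-diyl)]di(butan-1-one), symmetric dimer | CCCC(=O)c1c(O)cc(O)c(Cc2c(O)cc(O)c(C(=O)CCC)c2O)c1O | intermediate
5 | iodomethane | CI | starting material
6 | 1-[3-[(3-butanoyl-2,4,6-trihydroxyphenyl)methyl]-2,4,6-trihydroxy-5-methylphenyl]butan-1-one (formed in the flask) | CCCC(=O)c1c(O)c(C)c(O)c(Cc2c(O)cc(O)c(C(=O)CCC)c2O)c1O | intermediate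
7 | 2-butanoyl-6-[(3-butanoyl-2,4,6-trihydroxyphenyl)methyl]-3,5-dihydroxy-4,4-dimethylcyclohexa-2,5-dien-1-one, ring A–ring B dimer | CCCC(=O)C1=C(O)C(C)(C)C(O)=C(Cc2c(O)cc(O)c(C(=O)CCC)c2O)C1=O | intermediate
8 | 1-(2,6-dihydroxy-4-methoxyphenyl)butan-1-one, ring C monomer | CCCC(=O)c1c(O)cc(OC)cc1O | intermediate
9 | 2-butanoyl-6-[[3-butanoyl-5-[(dimethylamino)methyl]-2,4,6-trihydroxyphenyl]methyl]-3,5-dihydroxy-4,4-dimethylcyclohexa-2,5-dien-1-one, Mannich base | CCCC(=O)C1=C(O)C(C)(C)C(O)=C(Cc2c(O)c(CN(C)C)c(O)c(C(=O)CCC)c2O)C1=O | intermediate
10 | ring B ortho-quinone methide of 9 after loss of dimethylamine (formed in the flask) | C=C1C(O)=C(CC2=C(O)C(C)(C)C(O)=C(C(=O)CCC)C2=O)C(O)=C(C(=O)CCC)C1=O | intermediate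
11 | 2-butanoyl-6-[[3-butanoyl-5-[(3-butanoyl-2,4-dihydroxy-6-methoxyphenyl)methyl]-2,4,6-trihydroxyphenyl]methyl]-3,5-dihydroxy-4,4-dimethylcyclohexa-2,5-dien-1-one | CCCC(=O)C1=C(O)C(C)(C)C(O)=C(Cc2c(O)c(Cc3c(OC)cc(O)c(C(=O)CCC)c3O)c(O)c(C(=O)CCC)c2O)C1=O | target

**Step count**

Total: 5 steps. Longest linear sequence: 4 steps (steps 1, 2, 4, 5, from 1 through 4, 7 and 9 to 11); step 3 is a one-step branch that supplies 8.

**Steps most likely to fail**

Step 2 (key step). Methylation may spread over both rings instead of placing two methyl groups on one, may go to the bridge-bearing carbon C5 or to oxygen, and the methoxide may cleave and recombine the methylene bridge of 7 (retro-conjugate addition), which would exchange the halves and give symmetric dimers. The fallback sets out from 1 and comes back at 7, and it places the two methyl groups before the bridge is made. Treatment of 1 with CH3I and NaOCH3 in CH3OH should give the monomeric gem-dimethyl compound 2-butanoyl-3,5-dihydroxy-4,4-dimethylcyclohexa-2,5-dien-1-one F1, in which only the ring has to be distinguished from its over- and under-methylated relatives. Aminomethylation of the single remaining ring CH of F1 with bis(dimethylamino)methane should give 2-butanoyl-6-[(dimethylamino)methyl]-3,5-dihydroxy-4,4-dimethylcyclohexa-2,5-dien-1-one F2. Warming F2 in dioxane with an excess of 1 should then join the two different halves by elimination–addition and deliver 7, the excess of 1 keeping its second free carbon from reacting.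

Step 5. At the temperature needed to expel dimethylamine, the existing ring A–ring B bridge of 9 may cleave as well, since the ring A enolate is a competent leaving group, and the halves would then scramble; the quinone methide may also decompose or be captured twice by one molecule of 8. The fallback sets out from 8 and 7 and comes back at 11, omitting step 4, and it reverses the roles of the partners. Aminomethylation of 8 (kept in excess so that only one of its two equivalent carbons reacts) with bis(dimethylamino)methane should give 1-[3-[(dimethylamino)methyl]-2,6-dihydroxy-4-methoxyphenyl]butan-1-one F3. Warming F3 with 7 in dioxane should release the electrophile on ring C, the acidic ring A of 7 protonating the amine and so easing its loss, while 7 reacts only as a nucleophile through the free carbon of ring B and never carries two benzylic leaving groups on that ring.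

Step 1. Chain growth may not stop at the dimer, because 1 and the product 4 both keep free ring carbons that formaldehyde can hydroxymethylate, so trimers and higher oligomers would form and be hard to separate. The fallback sets out from 1 and comes back at 4, and it replaces the one-pot condensation by a stepwise sequence with no free formaldehyde. Aminomethylation of 1 (in excess) with bis(dimethylamino)methane should give the mono-Mannich base 1-[3-[(dimethylamino)methyl]-2,4,6-trihydroxyphenyl]butan-1-one F4, which is purified before any dimer exists. F4 is then added slowly to a warm dioxane solution of a large excess of 1, so that the electrophile is released at low concentration and meets almost only monomer, giving 4 by elimination–addition.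

**Further compounds**

F1 | step 2 | 2-butanoyl-3,5-dihydroxy-4,4-dimethylcyclohexa-2,5-dien-1-one | CCCC(=O)C1=C(O)C(C)(C)C(O)=CC1=O
F2 | step 2 | 2-butanoyl-6-[(dimethylamino)methyl]-3,5-dihydroxy-4,4-dimethylcyclohexa-2,5-dien-1-one | CCCC(=O)C1=C(O)C(C)(C)C(O)=C(CN(C)C)C1=O
F3 | step 5 | 1-[3-[(dimethylamino)methyl]-2,6-dihydroxy-4-methoxyphenyl]butan-1-one | CCCC(=O)c1c(O)cc(OC)c(CN(C)C)c1O
F4 | step 1 | 1-[3-[(dimethylamino)methyl]-2,4,6-trihydroxyphenyl]butan-1-one | CCCC(=O)c1c(O)cc(O)c(CN(C)C)c1O
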